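**Assumption:** the SMILES is read as (2R,3S) (ester on the B-ring oxygen meta to C1', 4'-OH free). (+)-Catechin (dried from its commercial hydrate) and 3,4,5-tris(benzyloxy)benzoic acid are taken as inexpensive catalogue compounds.

**Catalyst for step 2** (made separately, used at 20 mol %, not a route compound): Cat-A = (4S)-2-methoxy-3-[(1-methyl-1H-imidazol-2-yl)methyl]-4-(propan-2-yl)-1,3-oxazolidine, COC1OC[C@H](C(C)C)N1Cc1nccn1C.

## Retrosynthetic overview

1. The target is cut at C–O bonds only. The galloyl ring comes from tri-O-benzylgallic acid 1 (activated as acid chloride 2); the flavan core with both stereocentres (2R,3S) comes from (+)-catechin 3.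
2. Key disconnection: the aryl ester bond O3'–C(=O). It is made by site-selective galloyl transfer from 2 to the 3'-OH of unprotected 3, through an O3-docked catalyst adduct 4, giving tri-O-benzyl ester 5.
3. Last disconnection: the three benzyl ethers of 5, removed by neutral hydrogenolysis to give target 6.
4. Rings: none is built. The chroman A/C bicycle, the B ring and the galloyl ring are all present in 1 and 3.

## Route

Step 1
Reactants: 1 3,4,5-tris(benzyloxy)benzoic acid
Product: 2 tri-O-benzylgalloyl chloride [3,4,5-tris(benzyloxy)benzoyl chloride]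
Conditions: (COCl)2 (1.5 equiv), DMF (cat.), CH2Cl2, 0 °C to rt; evaporate, strip with toluene, use crude
Reagents that add atoms: oxalyl chloride, ClC(=O)C(=O)Cl
Why: Vilsmeier-type acid chloride formation (nucleophilic acyl substitution via the DMF-derived chloroiminium activator) is routine for electron-rich benzoic acids; the benzyl ethers are inert and no stereocentre is involved.

Step 2
Reactants: 2 tri-O-benzylgalloyl chloride; 3 (+)-catechin
Product: 5 (+)-catechin 3'-O-[3,4,5-tris(benzyloxy)benzoate], via O3-docked catalyst adduct 4 (not isolated)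
Conditions: Cat-A (20 mol %), 2,4,6-collidine (1.3 equiv), collidine·HCl (5 mol %), THF, −20 °C, slow addition of 2 (1.1 equiv); then MeOH, AcOH; silica with 0.5% AcOH
Reagents that add atoms: none
Why: Proposed new method: Cat-A exchanges its OMe for the only aliphatic hydroxyl of 3 (O3; acid-catalysed orthoaminal exchange, phenols bind far more weakly) to give docked adduct 4, whose N-methylimidazole arm is acylated by 2 and hands the galloyl group intramolecularly to the phenol it can reach, O3' (estimated about 4.7 Å from O3, B ring free to rotate into line), rather than O4' (about 6.5 Å, pointing away), O7, or O5 (about 5 Å on the opposite, C4 flank; the (4S) catalyst is chosen on the design premise that it projects its arm over the C2 flank of the (3S)-carbinol); exchange with fresh 3 then releases 5 and turns the catalyst over, collidine is too weak a base to ionise phenols so undirected acylation and 3'→4' acyl migration stay slow, and C2/C3 are untouched; closest known reaction type: reversible-covalent scaffolding-catalysed site-selective acylation of cis-1,2-diols, here stretched to a 1,7-related alcohol/phenol pair on an unprotected polyphenol.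

Step 3
Reactants: 5 (+)-catechin 3'-O-[3,4,5-tris(benzyloxy)benzoate]
Product: 6 target
Conditions: H2 (1 atm), 20% Pd(OH)2/C, EtOAc–THF (1:1), rt; filter, concentrate below 30 °C, Sephadex LH-20 if needed
Reagents that add atoms: none
Why: Heterogeneous Pd-catalysed hydrogenolysis (O-debenzylation) of the three benzyl aryl ethers under neutral aprotic conditions leaves the aryl ester and the chroman C2–O1 bond intact; with no base present the galloyl group stays on O3', and the (2R,3S) stereocentres are not touched.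

## Compound list

1 | 3,4,5-tris(benzyloxy)benzoic acid (tri-O-benzylgallic acid; achiral) | OC(=O)c1cc(OCc2ccccc2)c(OCc2ccccc2)c(OCc2ccccc2)c1 | starting material
2 | 3,4,5-tris(benzyloxy)benzoyl chloride (achiral) | ClC(=O)c1cc(OCc2ccccc2)c(OCc2ccccc2)c(OCc2ccccc2)c1 | intermediate
3 | (+)-catechin, (2R,3S)-2-(3,4-dihydroxyphenyl)-3,4-dihydro-2H-chromene-3,5,7-triol | Oc1ccc([C@H]2Oc3cc(O)cc(O)c3C[C@@H]2O)cc1O | starting material
4 | O3-docked catalyst adduct: (+)-catechin bound through O3 to C2 of the (4S)-4-isopropyl-3-[(1-methylimidazol-2-yl)methyl]oxazolidine unit of Cat-A (flavan 2R,3S; acetal carbon epimeric) | Oc1ccc([C@H]2Oc3cc(O)cc(O)c3C[C@@H]2OC4OC[C@H](C(C)C)N4Cc5nccn5C)cc1O | intermediate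
5 | 2-hydroxy-5-[(2R,3S)-3,5,7-trihydroxy-3,4-dihydro-2H-chromen-2-yl]phenyl 3,4,5-tris(benzyloxy)benzoate | O=C(Oc1cc([C@H]2Oc3cc(O)cc(O)c3C[C@@H]2O)ccc1O)c1cc(OCc2ccccc2)c(OCc2ccccc2)c(OCc2ccccc2)c1 | intermediate
6 | 2-hydroxy-5-[(2R,3S)-3,5,7-trihydroxy-3,4-dihydro-2H-chromen-2-yl]phenyl 3,4,5-trihydroxybenzoate | O=C(Oc1cc([C@H]2Oc3cc(O)cc(O)c3C[C@@H]2O)ccc1O)c1cc(O)c(O)c(O)c1 | target

## Step count and risks

Total step count: 3. Longest linear sequence: 3 steps (1 → 2 → 5 → 6; two steps from 3).

**Steps most likely to fail, in order of risk:**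

Step 2 (the proposed new step). The risks are docking at a phenol, delivery to O5 instead of O3', or slow turnover; the mirror-image catalyst is the first variable to change. The 3'- versus 4'-ester assignment is made by HMBC. The fallback uses known chemistry only; it sets out from 3 and comes back to the route at 6. 3 is ketalised at the catechol with dichlorodiphenylmethane (K2CO3, MeCN) to 3',4'-O-(diphenylmethylene)-(+)-catechin F1. The two A-ring phenols are benzylated (BnBr, K2CO3, DMF; the 3-OH stays free) to 5,7-di-O-benzyl-3',4'-O-(diphenylmethylene)-(+)-catechin F2. The ketal is hydrolysed (AcOH–H2O, 80 °C) to 5,7-di-O-benzyl-(+)-catechin F3. F3 is mono-acylated with 2 (1.0 equiv, Et3N, CH2Cl2, −40 °C), which gives 5,7-di-O-benzyl-(+)-catechin 3'-O-[3,4,5-tris(benzyloxy)benzoate] F4 together with its regioisomer 5,7-di-O-benzyl-(+)-catechin 4'-O-[3,4,5-tris(benzyloxy)benzoate] F5. The two are separated by chromatography; F5 is re-equilibrated with catalytic Et3N and recycled. F4 is hydrogenolysed under the conditions of step 3 to 6.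

Step 3. If the hydrogenolysis is slow (catalyst fouling by the polyphenol) or needs protic additives, the freed 4'-OH can take over the galloyl group (3'→4' migration) or the aryl ester can be solvolysed. The fallback replaces benzyl by silyl protection and reduction by fluoride cleavage; it sets out from 3 and comes back at 6. Commercial gallic acid (OC(=O)c1cc(O)c(O)c(O)c1) is persilylated (TBSCl, imidazole, DMF) to tert-butyldimethylsilyl 3,4,5-tris(tert-butyldimethylsilyloxy)benzoate F6. F6 is converted directly with (COCl)2/cat. DMF into 3,4,5-tris(tert-butyldimethylsilyloxy)benzoyl chloride F7. F7 is coupled with 3 under the step 2 conditions to (+)-catechin 3'-O-[3,4,5-tris(tert-butyldimethylsilyloxy)benzoate] F8. F8 is desilylated with HF·pyridine (THF, 0 °C) to 6.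

Step 1. This is the least risky step. Residual HCl or chloroiminium salt in crude 2 could drive undirected acylation in step 2, and 2 hydrolyses on handling. The fallback uses a halide-free acyl donor; it sets out from 1 and comes back at 5. 1 is dehydrated with DCC (0.5 equiv, CH2Cl2) to 3,4,5-tris(benzyloxy)benzoic anhydride F9. F9 is used in place of 2 in step 2 (the docked imidazole is acylated by the anhydride, the carboxylate serves as the base) to give 5.

## Further compounds

F1 | step 2 | 3',4'-O-(diphenylmethylene)-(+)-catechin (2R,3S) | c1cc([C@H]2Oc3cc(O)cc(O)c3C[C@@H]2O)cc2OC(c3ccccc3)(c3ccccc3)Oc12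
F2 | step 2 | 5,7-di-O-benzyl-3',4'-O-(diphenylmethylene)-(+)-catechin (2R,3S) | c1cc([C@H]2Oc3cc(OCc4ccccc4)cc(OCc4ccccc4)c3C[C@@H]2O)cc2OC(c3ccccc3)(c3ccccc3)Oc12
F3 | step 2 | 5,7-di-O-benzyl-(+)-catechin (2R,3S) | Oc1ccc([C@H]2Oc3cc(OCc4ccccc4)cc(OCc4ccccc4)c3C[C@@H]2O)cc1O
F4 | step 2 | 5,7-di-O-benzyl-(+)-catechin 3'-O-[3,4,5-tris(benzyloxy)benzoate] (2R,3S) | O=C(Oc1cc([C@H]2Oc3cc(OCc4ccccc4)cc(OCc4ccccc4)c3C[C@@H]2O)ccc1O)c1cc(OCc2ccccc2)c(OCc2ccccc2)c(OCc2ccccc2)c1
F5 | step 2 | 5,7-di-O-benzyl-(+)-catechin 4'-O-[3,4,5-tris(benzyloxy)benzoate] (2R,3S) | O=C(Oc1ccc([C@H]2Oc3cc(OCc4ccccc4)cc(OCc4ccccc4)c3C[C@@H]2O)cc1O)c1cc(OCc2ccccc2)c(OCc2ccccc2)c(OCc2ccccc2)c1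
F6 | step 3 | tert-butyldimethylsilyl 3,4,5-tris(tert-butyldimethylsilyloxy)benzoate | CC(C)(C)[Si](C)(C)OC(=O)c1cc(O[Si](C)(C)C(C)(C)C)c(O[Si](C)(C)C(C)(C)C)c(O[Si](C)(C)C(C)(C)C)c1
F7 | step 3 | 3,4,5-tris(tert-butyldimethylsilyloxy)benzoyl chloride | ClC(=O)c1cc(O[Si](C)(C)C(C)(C)C)c(O[Si](C)(C)C(C)(C)C)c(O[Si](C)(C)C(C)(C)C)c1
F8 | step 3 | (+)-catechin 3'-O-[3,4,5-tris(tert-butyldimethylsilyloxy)benzoate] (2R,3S) | O=C(Oc1cc([C@H]2Oc3cc(O)cc(O)c3C[C@@H]2O)ccc1O)c1cc(O[Si](C)(C)C(C)(C)C)c(O[Si](C)(C)C(C)(C)C)c(O[Si](C)(C)C(C)(C)C)c1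
F9 | step 1 | 3,4,5-tris(benzyloxy)benzoic anhydride | O=C(OC(=O)c1cc(OCc2ccccc2)c(OCc2ccccc2)c(OCc2ccccc2)c1)c1cc(OCc2ccccc2)c(OCc2ccccc2)c(OCc2ccccc2)c1
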